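**Retrosynthetic overview**
1. Numbering used: dioxolane O1–O2–C3(Me)(CH2CO2Me)–C4–C5(Me)(trienyl); the target is (3R,5S). Ring oxygen O2 on C3 lies β to the ester carbonyl and is tied to C5 through O1–C5–C4, so the ring is the 5-exo-trig peroxy-Michael adduct of a C5 hydroperoxide on a C2=C3 (E)-enoate, the presumed biosynthetic closure. Disconnect O2–C3.
2. The (7E,9E,12Z)-triene is cut at the diene σ-bond: Suzuki coupling of an (E)-alkenyl iodide on the finished dioxolane with a (1E,4Z)-heptadienylboronate, as the last step.
3. The C5–OOH centre comes from invertive perhydrolysis of an enantioenriched 2,2,4-trisubstituted oxetane. Its tertiary C–O centre is set by Sharpless epoxidation of a geraniol-type allylic alcohol made by carboalumination of deca-1,9-diyne.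
4. Ring order: oxirane (temporary), oxetane (temporary), then the 1,2-dioxolane in the key step; no ring is formed afterwards.

Key step: step 13

**Remarks and assumptions**
- The step 13 catalyst is defined as the antipode that delivers oxygen to the C3 face giving 3R.
- The catalyst carries a urea, not a thiourea, hydrogen-bond donor, because hydroperoxides oxidise thioureas.
- The carbinol centre made in step 4 is carried as both epimers (RS) and is erased in step 10.
- Deca-1,9-diyne, (3Z)-hex-3-en-1-ol and all reagents are taken as commercial.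

**Route**

Step 1
Reactants: 1 deca-1,9-diyne
Product: 3 (2E)-3-methylundec-2-en-10-yn-1-ol, via alkenylalane 2 (not isolated)
Conditions: AlMe3, Cp2ZrCl2 (cat.), CH2Cl2, 0 °C → rt, 1 in threefold excess; then (CH2O)n, THF, 0 °C → rt
Reagents that add atoms: trimethylaluminium C[Al](C)C; formaldehyde (as paraformaldehyde) C=O
Why: Zirconium-catalysed syn-carboalumination (Negishi) adds methyl to the internal and aluminium to the terminal carbon of one alkyne, and the alkenylalane is hydroxymethylated with retention, so the trisubstituted alkene is E; the excess of 1 keeps the second alkyne untouched.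

Step 2
Reactants: 3 (2E)-3-methylundec-2-en-10-yn-1-ol
Product: 4 [(2R,3R)-3-methyl-3-(oct-7-yn-1-yl)oxiran-2-yl]methanol
Conditions: Ti(OiPr)4 (cat.), D-(−)-diethyl tartrate, t-BuOOH, 4 Å MS, CH2Cl2, −20 °C
Reagents that add atoms: tert-butyl hydroperoxide CC(C)(C)OO
Why: Sharpless asymmetric epoxidation of an E trisubstituted (geraniol-type) allylic alcohol is reliably face-selective, and D-(−)-diethyl tartrate gives the 2R,3R epoxide, which fixes the tertiary C–O centre (the future C5, in the sense opposite to the target because step 8 inverts it).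

Step 3
Reactants: 4 [(2R,3R)-3-methyl-3-(oct-7-yn-1-yl)oxiran-2-yl]methanol
Product: 5 (2S,3R)-3-methyl-3-(oct-7-yn-1-yl)oxirane-2-carbaldehyde
Conditions: Dess–Martin periodinane, pyridine, CH2Cl2, 0 °C → rt
Reagents that add atoms: none
Why: Dess–Martin oxidation takes the primary epoxy alcohol to the epoxy aldehyde under buffered, non-epimerising conditions that leave the epoxide and the alkyne alone.

Step 4
Reactants: 5 (2S,3R)-3-methyl-3-(oct-7-yn-1-yl)oxirane-2-carbaldehyde
Product: 6 (1RS)-1-[(2R,3R)-3-methyl-3-(oct-7-yn-1-yl)oxiran-2-yl]ethan-1-ol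
Conditions: MeMgBr, THF, −78 °C
Reagents that add atoms: methylmagnesium bromide C[Mg]Br
Why: Grignard addition to the aldehyde at −78 °C is faster than epoxide opening or acetylide formation; the new carbinol centre is deliberately left uncontrolled because both epimers converge on ketone 14 in step 10.

Step 5
Reactants: 6 (1RS)-1-[(2R,3R)-3-methyl-3-(oct-7-yn-1-yl)oxiran-2-yl]ethan-1-ol
Product: 7 (2RS,4R)-4-methyldodec-11-yne-2,4-diol
Conditions: NaAlH2(OCH2CH2OMe)2, THF, 0 °C → rt
Reagents that add atoms: none
Why: The aluminium alkoxide of the carbinol delivers hydride within the molecule to the adjacent epoxide carbon (regioselective reductive opening of 2,3-epoxy alcohols to 1,3-diols), so the tertiary C–O bond and its R configuration are not touched.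

Step 6
Reactants: 7 (2RS,4R)-4-methyldodec-11-yne-2,4-diol
Product: 9 (2R,4RS)-2,4-dimethyl-2-(oct-7-yn-1-yl)oxetane, via mesylate 8 (not isolated)
Conditions: MsCl, Et3N, CH2Cl2, −10 °C; then KOtBu, THF, 0 °C → rt
Reagents that add atoms: none
Why: The secondary hydroxyl is sulfonylated selectively beside the tertiary one and the tertiary alkoxide then displaces the mesylate in a 4-exo-tet Williamson closure, which keeps the tertiary stereocentre because its C–O bond is not broken.

Step 7
Reactants: 9 (2R,4RS)-2,4-dimethyl-2-(oct-7-yn-1-yl)oxetane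
Product: 11 (2R,4RS)-2-[(7E)-8-iodooct-7-en-1-yl]-2,4-dimethyloxetane, via alkenylzirconocene chloride 10 (not isolated)
Conditions: Cp2Zr(H)Cl, THF, rt; then I2, 0 °C
Reagents that add atoms: iodine II
Why: Hydrozirconation of the terminal alkyne is syn and places zirconium on the terminal carbon, and iodinolysis proceeds with retention, so the E-alkenyl iodide needed for the final coupling is installed before any peroxide is present.

Step 8
Reactants: 11 (2R,4RS)-2-[(7E)-8-iodooct-7-en-1-yl]-2,4-dimethyloxetane
Product: 12 (2RS,4S,11E)-4-hydroperoxy-12-iodo-4-methyldodec-11-en-2-ol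
Conditions: H2O2 (anhydrous, Et2O solution), TMSOTf (0.3 equiv), Et2O, −78 → −20 °C
Reagents that add atoms: hydrogen peroxide OO
Why: Lewis-acid-activated 2,2-disubstituted oxetanes are opened by hydrogen peroxide at the more substituted carbon in a borderline SN2 process with inversion (stereospecific oxetane perhydrolysis), which turns the R tertiary C–O centre into the S C–OOH centre of the target and frees the carbinol for step 10.

Step 9
Reactants: 12 (2RS,4S,11E)-4-hydroperoxy-12-iodo-4-methyldodec-11-en-2-ol
Product: 13 (2RS,4S,11E)-12-iodo-4-[(2-methoxypropan-2-yl)peroxy]-4-methyldodec-11-en-2-ol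
Conditions: 2-methoxypropene (1.1 equiv), PPTS (cat.), CH2Cl2, −20 °C
Reagents that add atoms: 2-methoxypropene COC(C)=C
Why: Acid-catalysed addition to the enol ether is much faster for the hydroperoxide (more acidic O–H, α-effect nucleophile) than for the secondary alcohol, so one equivalent of 2-methoxypropene at low temperature masks the OOH group selectively as its peroxyketal.

Step 10
Reactants: 13 (2RS,4S,11E)-12-iodo-4-[(2-methoxypropan-2-yl)peroxy]-4-methyldodec-11-en-2-ol
Product: 14 (4S,11E)-12-iodo-4-[(2-methoxypropan-2-yl)peroxy]-4-methyldodec-11-en-2-one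
Conditions: Dess–Martin periodinane, pyridine, CH2Cl2, 0 °C → rt
Reagents that add atoms: none
Why: Buffered Dess–Martin oxidation converts both carbinol epimers into one methyl ketone without acid that would cleave the peroxyketal.

Step 11
Reactants: 14 (4S,11E)-12-iodo-4-[(2-methoxypropan-2-yl)peroxy]-4-methyldodec-11-en-2-one
Product: 15 methyl (2E,5S,12E)-13-iodo-5-[(2-methoxypropan-2-yl)peroxy]-3,5-dimethyltrideca-2,12-dienoate
Conditions: (MeO)2P(O)CH2CO2Me, NaH, THF, 0 °C → rt; E isomer isolated by chromatography
Reagents that add atoms: trimethyl phosphonoacetate COC(=O)CP(=O)(OC)OC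
Why: Horner–Wadsworth–Emmons olefination of the methyl ketone should favour the E enoate (ester trans to the larger CH2 branch), and the geometric isomers are separated because the next steps need one alkene geometry.

Step 12
Reactants: 15 methyl (2E,5S,12E)-13-iodo-5-[(2-methoxypropan-2-yl)peroxy]-3,5-dimethyltrideca-2,12-dienoate
Product: 16 methyl (2E,5S,12E)-5-hydroperoxy-13-iodo-3,5-dimethyltrideca-2,12-dienoate
Conditions: AcOH/THF/H2O, rt; used at once
Reagents that add atoms: none
Why: Aqueous acetic acid hydrolyses the mixed peroxyketal to the free tertiary hydroperoxide, and without base the hydroperoxide does not add to the enoate, so 16 can be taken on as the open-chain compound.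

Step 13
Reactants: 16 methyl (2E,5S,12E)-5-hydroperoxy-13-iodo-3,5-dimethyltrideca-2,12-dienoate
Product: 17 methyl 2-[(3R,5S)-5-[(7E)-8-iodooct-7-en-1-yl]-3,5-dimethyl-1,2-dioxolan-3-yl]acetate
Conditions: bifunctional iminophosphorane–urea organocatalyst (iminophosphorane of P(4-MeOC6H4)3 on a tert-leucine-derived 3,5-bis(trifluoromethyl)phenylurea scaffold, 10 mol% of the antipode that leads to the 3R product), Et2O, 0 °C → rt, dark
Reagents that add atoms: none
Why: Proposed new method: the iminophosphorane of the catalyst deprotonates the tertiary hydroperoxide (pKa about 13) to a peroxide anion that stays ion-paired with the chiral iminophosphonium while the urea N–H bonds hold the ester carbonyl, and the terminal peroxide oxygen then adds to C3 of the β-methyl enoate, the resulting ester enolate being protonated at C2 by the catalyst conjugate acid. The closest known reaction types are the amine-promoted cyclisation of hydroperoxy enoates to 1,2-dioxolane-3-acetates in fluorinated alcohols (the presumed biosynthetic closure, known but unselective at C3) and the bifunctional-iminophosphorane-catalysed enantioselective intramolecular oxa-Michael addition of alcohols to α,β-unsaturated esters; their combination on a hydroperoxide forming a fully substituted C–O centre is not known. The 1,2-dioxolane closes 5-exo-trig through the O2–C3 bond with O1–C5–C4 as tether. The new quaternary centre C3 is set by the catalyst, which exposes one face of the E-enoate to the peroxide, because the resident C5 centre (methyl against a linear alkyl) exerts almost no 1,3-induction; C5 itself is not touched. The step needs C3 facial selectivity, for which 16 offers a single alkene geometry and a single C5 configuration so that the facial preference of the catalyst translates into one diastereomer, and it needs conjugate addition to win over attack of the enolate on the O–O bond (epoxide formation), which the proton held next to the enolate on the catalyst secures. Base-induced Kornblum–DeLaMare cleavage is excluded because C3 and C5 of the product carry no hydrogen.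

Step 14
Reactants: 18 (3Z)-hex-3-en-1-ol
Product: 19 (3Z)-hex-3-enal
Conditions: Dess–Martin periodinane, CH2Cl2, 0 °C; crude aldehyde used at once
Reagents that add atoms: none
Why: Dess–Martin oxidation is neutral enough to give the β,γ-unsaturated aldehyde without moving the Z alkene into conjugation if the crude product is used at once.

Step 15
Reactants: 19 (3Z)-hex-3-enal
Product: 20 2-[(1E,4Z)-hepta-1,4-dien-1-yl]-4,4,5,5-tetramethyl-1,3,2-dioxaborolane
Conditions: CrCl2, LiI, Cl2CHB(pin), THF, rt
Reagents that add atoms: 2-(dichloromethyl)-4,4,5,5-tetramethyl-1,3,2-dioxaborolane ClC(Cl)B1OC(C)(C)C(C)(C)O1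
Why: Takai-type olefination with the geminal dichromium reagent formed from the dichloromethylboronate gives the E-alkenylboronate selectively under non-basic conditions that leave the skipped Z alkene in place.

Step 16
Reactants: 17 methyl 2-[(3R,5S)-5-[(7E)-8-iodooct-7-en-1-yl]-3,5-dimethyl-1,2-dioxolan-3-yl]acetate; 20 2-[(1E,4Z)-hepta-1,4-dien-1-yl]-4,4,5,5-tetramethyl-1,3,2-dioxaborolane
Product: 21 methyl 2-[(3R,5S)-3,5-dimethyl-5-[(7E,9E,12Z)-pentadeca-7,9,12-trien-1-yl]-1,2-dioxolan-3-yl]acetate
Conditions: PdCl2(dppf) (5 mol%), AsPh3, Cs2CO3, DMF/THF/H2O, rt, degassed, dark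
Reagents that add atoms: none
Why: Suzuki–Miyaura coupling joins the two sp2 carbons with retention of both alkene geometries to give the E,E-diene, and the di-tertiary dioxolane, which has no α-hydrogen, should tolerate zerovalent palladium and carbonate at room temperature as hindered dialkyl peroxides are known to do in palladium cross-couplings.

**Compound list**
1 | deca-1,9-diyne | C#CCCCCCCC#C | starting material
2 | dimethyl[(1E)-2-methyldec-1-en-9-yn-1-yl]alane | C[Al](C)/C=C(\C)CCCCCCC#C | intermediate
3 | (2E)-3-methylundec-2-en-10-yn-1-ol | OC/C=C(\C)CCCCCCC#C | intermediate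
4 | [(2R,3R)-3-methyl-3-(oct-7-yn-1-yl)oxiran-2-yl]methanol | C#CCCCCCC[C@@]1(C)O[C@@H]1CO | intermediate
5 | (2S,3R)-3-methyl-3-(oct-7-yn-1-yl)oxirane-2-carbaldehyde | C#CCCCCCC[C@@]1(C)O[C@@H]1C=O | intermediate
6 | (1RS)-1-[(2R,3R)-3-methyl-3-(oct-7-yn-1-yl)oxiran-2-yl]ethan-1-ol | C#CCCCCCC[C@@]1(C)O[C@@H]1C(C)O | intermediate
7 | (2RS,4R)-4-methyldodec-11-yne-2,4-diol | C#CCCCCCC[C@](O)(C)CC(C)O | intermediate
8 | (2RS,4R)-4-hydroxy-4-methyldodec-11-yn-2-yl methanesulfonate | C#CCCCCCC[C@](O)(C)CC(C)OS(C)(=O)=O | intermediate
9 | (2R,4RS)-2,4-dimethyl-2-(oct-7-yn-1-yl)oxetane | C#CCCCCCC[C@]1(C)CC(C)O1 | intermediate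
10 | chlorobis(cyclopentadienyl){(1E)-8-[(2R,4RS)-2,4-dimethyloxetan-2-yl]oct-1-en-1-yl}zirconium | Cl[Zr](/C=C/CCCCCC[C@]1(C)CC(C)O1)(C1C=CC=C1)C1C=CC=C1 | intermediate
11 | (2R,4RS)-2-[(7E)-8-iodooct-7-en-1-yl]-2,4-dimethyloxetane | I/C=C/CCCCCC[C@]1(C)CC(C)O1 | intermediate
12 | (2RS,4S,11E)-4-hydroperoxy-12-iodo-4-methyldodec-11-en-2-ol | I/C=C/CCCCCC[C@@](OO)(C)CC(C)O | intermediate
13 | (2RS,4S,11E)-12-iodo-4-[(2-methoxypropan-2-yl)peroxy]-4-methyldodec-11-en-2-ol | I/C=C/CCCCCC[C@@](OOC(C)(C)OC)(C)CC(C)O | intermediate
14 | (4S,11E)-12-iodo-4-[(2-methoxypropan-2-yl)peroxy]-4-methyldodec-11-en-2-one | I/C=C/CCCCCC[C@@](OOC(C)(C)OC)(C)CC(C)=O | intermediate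
15 | methyl (2E,5S,12E)-13-iodo-5-[(2-methoxypropan-2-yl)peroxy]-3,5-dimethyltrideca-2,12-dienoate | I/C=C/CCCCCC[C@@](OOC(C)(C)OC)(C)C/C(C)=C/C(=O)OC | intermediate
16 | methyl (2E,5S,12E)-5-hydroperoxy-13-iodo-3,5-dimethyltrideca-2,12-dienoate | I/C=C/CCCCCC[C@@](OO)(C)C/C(C)=C/C(=O)OC | intermediate
17 | methyl 2-[(3R,5S)-5-[(7E)-8-iodooct-7-en-1-yl]-3,5-dimethyl-1,2-dioxolan-3-yl]acetate | I/C=C/CCCCCC[C@@]1(C)C[C@](C)(CC(=O)OC)OO1 | intermediate
18 | (3Z)-hex-3-en-1-ol | CC/C=C\CCO | starting material
19 | (3Z)-hex-3-enal | CC/C=C\CC=O | intermediate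
20 | 2-[(1E,4Z)-hepta-1,4-dien-1-yl]-4,4,5,5-tetramethyl-1,3,2-dioxaborolane | CC/C=C\C/C=C/B1OC(C)(C)C(C)(C)O1 | intermediate
21 | methyl 2-[(3R,5S)-3,5-dimethyl-5-[(7E,9E,12Z)-pentadeca-7,9,12-trien-1-yl]-1,2-dioxolan-3-yl]acetate | CC/C=C\C/C=C/C=C/CCCCCC[C@@]1(C)C[C@](C)(CC(=O)OC)OO1 | target

**Step count and risks**
Total steps: 16. Longest linear sequence: 14 (steps 1–13, then step 16).

Steps most likely to fail:

Step 13 (proposed new method). The catalyst may not override the absent substrate bias, giving poor facial selectivity at C3. Addition to the β,β-disubstituted enoate may also be slow enough for unselective background closure or retro-addition to erode the selectivity, or the enolate may attack the O–O bond. The fallback uses known chemistry and replaces conjugate addition by C–C bond formation at a preformed ring. It sets out from ketone 14: PPTS in MeOH removes the peroxyketal, and the freed hydroperoxy ketone closes and is ketalised to (3RS,5S)-5-[(7E)-8-iodooct-7-en-1-yl]-3-methoxy-3,5-dimethyl-1,2-dioxolane F1. TiCl4 in CH2Cl2 at −78 °C ionises F1 to the cyclic peroxycarbenium ion, which is trapped by 1-(tert-butyldimethylsilyloxy)-1-methoxyethene. After chromatographic separation from its C3 epimer this should give 17, where the route is rejoined; steps 11 to 13 are bypassed.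

Step 11. Enolisation of ketone 14 by the phosphonate anion can expel the β-peroxy group (E1cB loss of the protected peroxide), and the alkene may form with a low E preference. The fallback changes from an equilibrating phosphonate olefination to an irreversible low-temperature addition–elimination. It sets out from 14: Peterson olefination with the lithium enolate of methyl (trimethylsilyl)acetate (LDA, THF, −78 °C, then warming) should give 15 after removal of the Z isomer. The route is rejoined at 15, and this detour makes no compound that is absent from the list (F0).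

Step 16. Zerovalent palladium may insert into or reduce the O–O bond, or the aqueous carbonate may hydrolyse the ester, before coupling is complete. The fallback is palladium-free and base-free. It sets out from aldehyde 19: Takai-type olefination with Bu3SnCHBr2, CrCl2 and LiI in THF/DMF gives tributyl[(1E,4Z)-hepta-1,4-dien-1-yl]stannane F2. F2 is joined to 17 by copper thiophene-2-carboxylate, Cu(O2CC4H3S) (monovalent copper), in NMP at 0 °C → rt, which should give 21 directly, where the route ends.

**Further compounds**
F1 | step 13 | (3RS,5S)-5-[(7E)-8-iodooct-7-en-1-yl]-3-methoxy-3,5-dimethyl-1,2-dioxolane | I/C=C/CCCCCC[C@@]1(C)CC(C)(OC)OO1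
F0 | step 11 | none | none
F2 | step 16 | tributyl[(1E,4Z)-hepta-1,4-dien-1-yl]stannane | CC/C=C\C/C=C/[Sn](CCCC)(CCCC)CCCC
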